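Target numbering (C1–C7) is used for every intermediate. The configurations of 3 and 5 were re-derived centre by centre against 19 (O1 and O2 on one ring face, O3 on the other) and agree, so no structure needed correction. The one change to the design is that O3 travels through the enolate step as a silyl ether, not as the benzoate.

## Structural features

The target is a monocyclic cyclohexenone: one six-membered carbocycle (C1–C6) with the carbonyl at C6 conjugated to C4=C5, and a single exocyclic carbon, C7, attached to C1 as a benzoyloxymethyl arm. Three contiguous stereocentres sit on C1–C2–C3. C1 is a quaternary tertiary carbinol (free OH, C7) directly beside the ketone, C2 carries the acetate, and C3, allylic to C4=C5, carries the second benzoate. O1 and O2 are cis and O3 is trans to O2 (1S,2S,3R in this numbering). The molecule is fragile toward base: the γ-benzoyloxy enone can eliminate and aromatise, the esters can migrate between neighbouring oxygens (O3/O2, O7/O1), and any intermediate with O7 free is a β-hydroxy ketone open to retro-aldol loss of C7. The real difficulty is the oxygenated quaternary centre C1 with its configuration fixed relative to C2, together with telling four oxygens apart (O1 free, O2 acetyl, O3 and O7 benzoyl). The key step exploits the 1,4-relationship of the oxygens on C3 and C6 across C4=C5, which is the pattern left by [4+2] addition of O2 to a C3=C4–C5=C6 diene. The cis-C1,C2-diol is the pattern of a microbial arene cis-dihydrodiol, and a bromine on C6 of that diene marks the peroxide carbon that becomes the carbonyl.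

## Logic of the disconnections

19 ⇒ 17 + 18. The O2–acetyl bond is cut first because acylation of a secondary hydroxyl beside a tertiary one is the most selective of the ester formations. The gain is a precursor with only two kinds of ester. The forward step must acylate O2 without touching O1 and without letting the C3 benzoate migrate.

17 ⇒ 16. The two C–O bonds of an isopropylidene ketal spanning O1 and O2 are restored. This keeps the cis-diol masked through all earlier base and acylation steps and makes O3 and O7 the only free hydroxyls when the benzoates go on. The forward step must hydrolyse the ketal under acid mild enough for two benzoates and the enone.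

16 ⇒ 14 + 15. Both benzoate acyl–oxygen bonds (O3 and O7) are cut together, since the two esters are identical and the two hydroxyls are the only free ones. One operation replaces two. The forward step needs complete acylation of a neopentyl-type primary hydroxyl without base-induced retro-aldol.

14 ⇒ 13. The O3–silicon bond is put back so that O3 carries neither an acidic proton nor an electrophilic acyl group during the enolate step. The forward removal must spare the ketal and must not be basic.

13 ⇒ 9 + 10 (through 11 and 12). The C1–C7 bond is cut as an aldol bond, which removes the quaternary centre and the only exocyclic carbon and leaves a plain C6 ring. The forward step demands α′-enolisation of an enone at a carbon bearing oxygen, survival of the β-oxygen on C2, and attack on the face that keeps O1 cis to O2. The cis-fused dioxolane is relied on for the last two.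

9 ⇒ 7 + 8. The O3–silicon bond is cut, a routine protection that simplifies to a known type of hydroxy enone.

7 ⇒ 5 (through 6). The C6 carbonyl is traced back to a carbon bearing both bromine and a peroxide oxygen, and the C3 hydroxyl to the other peroxide oxygen. Reductive O–O cleavage then delivers ketone and alcohol regiospecifically in one operation. The forward step needs a reductant that cleaves O–O without touching the alkene or the ketal.

5 ⇒ 3 + 4. The C3–O and C6–O bonds are cut in a retro-[4+2] sense. One ring, two C–O bonds and the C3 stereocentre are removed at once, leaving a diene that carries only the diol stereocentres. The forward step must add O2 to the face opposite the dioxolane and outrun diene dimerisation.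

3 ⇒ 1 + 2. The ketal C–O bonds are cut to reach the commercial, enantiopure microbial diol. The forward step must avoid acid-induced dehydration of the dihydrodiol to a phenol.

## Other disconnections considered

Alternative 1: Ferrier carbocyclisation from a sugar.
- **Cut and key step:** the C5–C6 bond of the carbocycle, tracing the ring back to the pyranose of 2-deoxy-D-glucose A1. A1 would be turned into the hex-5-enopyranoside A2 (O3 benzoate, O4 silyl ether). Hg(OCOCF3)2 (divalent mercury) in aqueous acetone hydrates the exocyclic enol ether, the ring opens to a keto-aldehyde, and the mercury enolate closes by intramolecular aldol addition to cyclohexanone A3.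
- **In favour:** C2 and C3, with their trans relationship and the right absolute configuration, come straight from C4 and C3 of the sugar. No photochemistry or peroxide is involved, and A1 is a cheap, storable solid that does not dimerise. On availability and handling this alternative is the better one, and on C2/C3 control it is the equal of the chosen plan.
- **Against:** A3 has its carbonyl at C1, a superfluous carbinol at C5 and methylenes at C4 and C6. The C6 ketone, the C4=C5 alkene and the C1 carbinol bearing C7 all remain to be made. That means one-carbon homologation at the C1 ketone with O1 cis to O2, where the bulky C2 silyloxy group would be expected to steer reagents to the face giving the trans arrangement. It also means regioselective dehydration of C5–OH toward C4 and an allylic oxidation at C6. Mercury is an added burden.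
- **Comparison:** the ring-forming mechanism is at least as dependable as the photooxygenation. Structurally it is weaker at C1, where the chosen plan has the cis relationship enforced by a ring fusion. It is much longer: about five steps to A2 and seven or more after A3, against nine in all.

Alternative 2: ring-closing metathesis of a tartrate-derived dienone.
- **Cut and key step:** the C4=C5 double bond. The second-generation Grubbs catalyst RuCl2(H2IMes)(PCy3)(=CHPh) would join the C3 vinyl group and the C6 vinyl ketone of acyclic dienone A5, built from diethyl D-tartrate A4, to give cyclohexenone A6 with loss of ethylene.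
- **In favour:** A6 already holds the whole carbon skeleton, C7, the quaternary C1 carbinol, the enone in its final place and all three stereocentres. After it only protecting-group operations remain, with no strongly basic step on a base-sensitive enone. On the end-game this alternative is better than the chosen plan, which still has to form the C1–C7 bond. The metathesis is as reliable as the cycloaddition.
- **Against:** the difficulty moves into A5. Its quaternary C1 must be set by addition to an α-alkoxy ketone in an open chain, with no ring to enforce the outcome. A4 is the less common tartrate enantiomer, and A5 would need roughly nine or ten steps. After A6, removal of the trans-acetonide frees O2 and O3 together, and they must then be distinguished beside the free tertiary O1.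
- **Comparison:** equal on mechanism and better after the key step, but worse on C1 stereocontrol, on oxygen differentiation and on total length (about fifteen steps against nine).

Alternative 3: desymmetrising oxa-Michael addition on a p-quinol.
- **Cut and key step:** the C2–O bond, with O2 delivered from O1 through a boron tether. The achiral p-quinol A7 would be tethered as a B-phenyl boronate hemiester. A chiral tertiary amine–thiourea catalyst would direct the boron-bound oxygen to one of the two enantiotopic enone β-carbons, giving the cis-fused dioxaborolane A8.
- **In favour:** A7 is two steps from a cheap phenol. C7 and the quaternary C1 are present from the start, and the O1/O2 cis relationship is enforced by the tether exactly as it is by the dioxolane in the chosen plan (equal). Absolute configuration is set catalytically in one step. Up to the key step this is shorter than the chosen plan and better for C7.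
- **Against:** A8 has the carbonyl at C4, the alkene at C5=C6 and a methylene at C3. The target needs oxygen at C3 trans to O2, the alkene at C4=C5 and the ketone at C6. That means an α-oxygenation and a 1,3-transposition of the enone, whose usual reagents (hydrazine, hydrides, peroxide) clash with the benzoate and the boronate. Enantiopurity would depend on the catalyst, whereas the microbial diol is enantiopure.
- **Comparison:** better before the key step, markedly worse after it, and less secure in absolute configuration. Overall length would be similar or longer, with more redox manipulation.

Key step: step 2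

Assumption: monomeric formaldehyde 10 is generated immediately before use by thermal cracking of commercial paraformaldehyde.

## Route

Step 1
Reactants: 1 (1S,2S)-3-bromocyclohexa-3,5-diene-1,2-diol; 2 2,2-dimethoxypropane
Product: 3 (3aS,7aS)-4-bromo-2,2-dimethyl-3a,7a-dihydro-1,3-benzodioxole (acetonide of 1)
Conditions: 2,2-dimethoxypropane (3 equiv), p-TsOH·H2O (cat.), CH2Cl2, 0 °C → rt; Et3N quench; used fresh
Reagents that add atoms: 2,2-dimethoxypropane COC(C)(C)OC
Why: Acid-catalysed transketalisation of a cis-1,2-diol to its cis-fused dioxolane; brief exposure to catalytic acid and a basic quench avoid dehydrative aromatisation, and no stereocentre is touched.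

Step 2
Reactants: 3 acetonide of the bromodiene; 4 dioxygen (as singlet oxygen)
Product: 5 bridgehead-bromo endoperoxide acetonide (1-bromo-7,8-O-isopropylidene-2,3-dioxabicyclo[2.2.2]oct-5-ene-7,8-diol; peroxide bridge anti to the dioxolane)
Conditions: O2 (1 atm), 5,10,15,20-tetraphenylporphyrin (cat.), visible light, CH2Cl2, −30 °C; solution concentrated cold and used at once
Reagents that add atoms: dioxygen O=O
Why: Energy transfer from the photoexcited porphyrin turns ground-state O2 into singlet O2, which acts as a 2π heterodienophile toward the s-cis diene C3=C4–C5=C6 of 3 and forms the C3–O and C6–O bonds in one suprafacial, concerted (if asynchronous) [4+2] event. The closest known reaction type is the dye-sensitised photooxygenation of cyclic 1,3-dienes, including acetonides of arene cis-dihydrodiols, to 2,3-dioxabicyclo[2.2.2]oct-5-enes. The one ring that closes, the six-membered 1,2-dioxine (O–O, C3, C4=C5, C6), is formed by cycloaddition with both bonds made at the diene termini at once, so the peroxide bridge is necessarily cis across the carbocycle. The two new stereocentres, C3 and bridgehead C6, are therefore set together and by the same element: the cis-fused dioxolane, whose oxygens and endo methyl group cover one face, so O2 arrives on the other face and the C3–O bond ends up trans to O2 as 19 requires. The selectivities needed are facial (substrate-controlled as just described) and chemoselectivity for cycloaddition over the ene reaction and over Diels–Alder dimerisation of 3. The locked s-cis geometry should make [4+2] far faster than abstraction of the allylic C1–H or C2–H, and low temperature, dilution and freshly made 3 hold back dimerisation. Regiochemistry does not arise with a symmetrical dienophile; the bromine only lowers diene reactivity somewhat and ends on bridgehead C6, where it later decides which peroxide carbon becomes the ketone.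

Step 3
Reactants: 5 bridgehead-bromo endoperoxide acetonide
Product: 7 (3aS,7R,7aS)-7-hydroxy-2,2-dimethyl-7,7a-dihydro-1,3-benzodioxol-4(3aH)-one (C3 hydroxy enone; C6 ketone), via bromohydrin 6 (not isolated)
Conditions: thiourea (1.2 equiv), MeOH–H2O (20:1), 0 °C → rt; NaHCO3 work-up
Reagents that add atoms: none
Why: Thiourea reduction of an endoperoxide (sulfur attacks a peroxide oxygen, then solvolysis) cleaves only the O–O bond; the geminal bromohydrin 6 at C6 is a masked carbonyl and expels bromide at once, so C6 alone becomes the ketone while C3 keeps its hydroxyl. No stereocentre is formed or disturbed.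

Step 4
Reactants: 7 C3 hydroxy enone; 8 tert-butyldimethylsilyl chloride
Product: 9 (3aS,7R,7aR)-7-(tert-butyldimethylsilyloxy)-2,2-dimethyl-7,7a-dihydro-1,3-benzodioxol-4(3aH)-one (O3 silyl ether of 7; same spatial arrangement)
Conditions: TBSCl (1.2 equiv), imidazole (2.5 equiv), DMF, 0 °C → rt
Reagents that add atoms: tert-butyldimethylsilyl chloride CC(C)(C)[Si](C)(C)Cl
Why: Standard silyl chloride–imidazole silylation of a secondary allylic alcohol; it removes the acidic O3–H and keeps any electrophilic acyl group away from the enolate of the next step.

Step 5
Reactants: 9 O3 silyl ether enone; 10 formaldehyde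
Product: 13 (3aS,7R,7aS)-7-(tert-butyldimethylsilyloxy)-3a-(hydroxymethyl)-2,2-dimethyl-7,7a-dihydro-1,3-benzodioxol-4(3aH)-one (C7 on C1; O1 cis to O2), via lithium dienolate 11 (not isolated), via lithium aldolate 12 (not isolated)
Conditions: LiN(iPr)2 (LDA, 1.1 equiv), THF, −78 °C; HCHO (gas, from cracked paraformaldehyde), −78 °C; AcOH, −78 °C → rt
Reagents that add atoms: formaldehyde C=O
Why: Crossed aldol addition of a kinetically formed lithium cross-conjugated dienolate (α′-deprotonation of an enone at C1) to formaldehyde. The dioxolane holds the C2–O bond near the nodal plane of the enolate, which should retard β-elimination at −78 °C, as with enolates of other dioxolane-protected α,β-dihydroxy carbonyl compounds. The new quaternary C1 is set by the ring fusion: C7 adds to the face that keeps the 5/6 system cis-fused, so O1 stays cis to O2.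

Step 6
Reactants: 13 C1 hydroxymethyl ketone silyl ether
Product: 14 (3aS,7R,7aS)-7-hydroxy-3a-(hydroxymethyl)-2,2-dimethyl-7,7a-dihydro-1,3-benzodioxol-4(3aH)-one (O3,O7-diol)
Conditions: HF·pyridine, pyridine, THF, 0 °C → rt
Reagents that add atoms: none
Why: Fluoride cleavage of a secondary silyl ether under buffered, weakly acidic conditions, which should spare the acetonide and avoid the alkoxides that could trigger retro-aldol loss of C7.

Step 7
Reactants: 14 O3,O7-diol; 15 benzoyl chloride
Product: 16 [(3aS,7R,7aS)-7-(benzoyloxy)-2,2-dimethyl-4-oxo-7,7a-dihydro-1,3-benzodioxol-3a(4H)-yl]methyl benzoate (acetonide of 17)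
Conditions: BzCl (2.5 equiv), pyridine, DMAP (cat.), CH2Cl2, 0 °C → rt
Reagents that add atoms: benzoyl chloride O=C(Cl)c1ccccc1
Why: DMAP-catalysed O-acylation with an acid chloride; the allylic secondary O3–H and the primary O7–H are the only free hydroxyls (O1 and O2 are locked in the ketal), so both benzoates go on in one operation.

Step 8
Reactants: 16 dibenzoate acetonide
Product: 17 zeylenone, [(1S,5R,6S)-5-(benzoyloxy)-1,6-dihydroxy-2-oxocyclohex-3-en-1-yl]methyl benzoate
Conditions: TFA–H2O (4:1), CH2Cl2, 0 °C → rt
Reagents that add atoms: none
Why: Acid-catalysed hydrolysis of an isopropylidene ketal; benzoates and the enone tolerate aqueous TFA at or below room temperature, and the acidic medium keeps base-promoted acyl migration and β-elimination out of play.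

Step 9
Reactants: 17 zeylenone; 18 acetic anhydride
Product: 19 2-O-acetylzeylenone, [(1S,5R,6S)-6-acetoxy-5-(benzoyloxy)-1-hydroxy-2-oxocyclohex-3-en-1-yl]methyl benzoate
Conditions: Ac2O (1.5 equiv), pyridine, CH2Cl2, 0 °C → rt
Reagents that add atoms: acetic anhydride CC(=O)OC(C)=O
Why: Chemoselective O-acetylation: the secondary C2 hydroxyl should react with Ac2O/pyridine far faster than the hindered tertiary C1 hydroxyl beside the carbonyl; no stereocentre is touched.

## Compound list

1 | (1S,2S)-3-bromocyclohexa-3,5-diene-1,2-diol | O[C@H]1C=CC=C(Br)[C@H]1O | starting material
2 | 2,2-dimethoxypropane | COC(C)(C)OC | starting material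
3 | (3aS,7aS)-4-bromo-2,2-dimethyl-3a,7a-dihydro-1,3-benzodioxole | CC1(C)O[C@H]2C=CC=C(Br)[C@H]2O1 | intermediate
4 | dioxygen | O=O | starting material
5 | bridgehead-bromo endoperoxide acetonide (peroxide anti to dioxolane) | CC1(C)O[C@H]2[C@H]3C=C[C@](Br)(OO3)[C@H]2O1 | intermediate
6 | C6 bromohydrin, C3 alcohol acetonide | CC1(C)O[C@H]2[C@H](O)C=C[C@](Br)(O)[C@H]2O1 | intermediate (not isolated)
7 | (3aS,7R,7aS)-7-hydroxy-2,2-dimethyl-7,7a-dihydro-1,3-benzodioxol-4(3aH)-one | CC1(C)O[C@H]2[C@H](O)C=CC(=O)[C@H]2O1 | intermediate
8 | tert-butyldimethylsilyl chloride | CC(C)(C)[Si](C)(C)Cl | starting material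
9 | (3aS,7R,7aR)-7-(tert-butyldimethylsilyloxy)-2,2-dimethyl-7,7a-dihydro-1,3-benzodioxol-4(3aH)-one | CC1(C)O[C@H]2[C@H](O[Si](C)(C)C(C)(C)C)C=CC(=O)[C@H]2O1 | intermediate
10 | formaldehyde | C=O | starting material
11 | lithium dienolate of 9 (C6–OLi, C1=C6) | [Li+].CC1(C)O[C@H]2[C@H](O[Si](C)(C)C(C)(C)C)C=CC([O-])=C2O1 | intermediate (not isolated)
12 | lithium aldolate (lithium alkoxide of 13 at O7) | [Li+].CC1(C)O[C@H]2[C@H](O[Si](C)(C)C(C)(C)C)C=CC(=O)[C@@]2(C[O-])O1 | intermediate (not isolated)
13 | (3aS,7R,7aS)-7-(tert-butyldimethylsilyloxy)-3a-(hydroxymethyl)-2,2-dimethyl-7,7a-dihydro-1,3-benzodioxol-4(3aH)-one | CC1(C)O[C@H]2[C@H](O[Si](C)(C)C(C)(C)C)C=CC(=O)[C@@]2(CO)O1 | intermediate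
14 | (3aS,7R,7aS)-7-hydroxy-3a-(hydroxymethyl)-2,2-dimethyl-7,7a-dihydro-1,3-benzodioxol-4(3aH)-one | CC1(C)O[C@H]2[C@H](O)C=CC(=O)[C@@]2(CO)O1 | intermediate
15 | benzoyl chloride | O=C(Cl)c1ccccc1 | starting material
16 | [(3aS,7R,7aS)-7-(benzoyloxy)-2,2-dimethyl-4-oxo-7,7a-dihydro-1,3-benzodioxol-3a(4H)-yl]methyl benzoate | CC1(C)O[C@H]2[C@H](OC(=O)c3ccccc3)C=CC(=O)[C@@]2(COC(=O)c3ccccc3)O1 | intermediate
17 | zeylenone, [(1S,5R,6S)-5-(benzoyloxy)-1,6-dihydroxy-2-oxocyclohex-3-en-1-yl]methyl benzoate | O[C@H]1[C@H](OC(=O)c2ccccc2)C=CC(=O)[C@]1(O)COC(=O)c1ccccc1 | intermediate
18 | acetic anhydride | CC(=O)OC(C)=O | starting material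
19 | 2-O-acetylzeylenone, [(1S,5R,6S)-6-acetoxy-5-(benzoyloxy)-1-hydroxy-2-oxocyclohex-3-en-1-yl]methyl benzoate | CC(=O)O[C@H]1[C@H](OC(=O)c2ccccc2)C=CC(=O)[C@]1(O)COC(=O)c1ccccc1 | target

## Step count and least certain steps

Total step count: 9. Longest linear sequence: 9 steps, from 1 to 19.

**Step 2 (key step).** The likely failure is loss of material, not wrong selectivity. Thermal Diels–Alder dimerisation of 3 can compete with a photooxygenation slowed by the electron-withdrawing bromine, and the bridgehead-bromo peroxide can decompose on warming or concentration. The fallback sets out from 3 and avoids oxygen cycloaddition and peroxides altogether. OsO4 (cat.) with N-methylmorpholine N-oxide in acetone–water should dihydroxylate the unhalogenated C3=C4 alkene on the face anti to the dioxolane to give the C3,C4-syn-diol F1. TBSOTf and 2,6-lutidine give the bis-silyl ether F2. Bromine–lithium exchange with t-BuLi at −78 °C, trapping with B(OMe)3 and oxidation with H2O2/NaOH convert the vinyl bromide through its enol into the C6 ketone F3. DBU then removes the β-silyloxy group on C4 by E1cB elimination and gives the enone. The route is rejoined at 9, with O3 already silylated, so steps 2 to 4 are replaced by four operations.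

**Step 5.** The main risks are β-elimination from dienolate 11 with opening of the dioxolane and aromatisation, proton transfer to the extended γ-enolate, or polymerisation of formaldehyde before it meets the enolate. These arise because the substrate is an α,β-dioxygenated enone under strongly basic conditions. The fallback sets out from 9 and avoids a free enolate. Soft enolisation with TMSOTf and Et3N in CH2Cl2 at 0 °C should give the trimethylsilyl dienol ether F4. Aqueous 37% HCHO with Yb(OTf)3 (cat.) in THF at room temperature then carries out the hydroxymethylation as a Lewis-acid-catalysed aqueous Mukaiyama aldol, on the same face for the same ring-fusion reason. The route is rejoined at 13.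

**Step 6.** The likely failure is retro-aldol loss of formaldehyde from the free β-hydroxy ketone, or partial loss of the ketal, if the desilylation needs long exposure. The fallback sets out from 13 and changes the order of events so that O7 is never free while the silyl group is removed. BzCl, pyridine and DMAP give the O7 benzoate O3 silyl ether F5. HF·pyridine then removes the silyl group to give the O7 benzoate C3 alcohol F6. A second benzoylation with BzCl, pyridine and DMAP rejoins the route at 16, at the cost of one extra step.

**Step 9.** The likely failure is base-promoted migration of the C3 benzoate to the free O2 before acetylation, or some acylation of the tertiary O1 if conditions are forced. Both would give regioisomeric esters. The fallback sets out from 17 and comes back at 19 with a different kind of acyl transfer. Immobilised Candida antarctica lipase B with vinyl acetate in tert-butyl methyl ether at 30–40 °C acetylates under neutral conditions through an acyl-enzyme, which accepts secondary but not tertiary alcohols and involves no base that could move the benzoate. No new isolated compound is involved.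

## Further compounds

F1 | step 2 | C3,C4-syn-diol of bromoalkene acetonide (both hydroxyls anti to the dioxolane) | CC1(C)O[C@H]2[C@H](O)[C@H](O)C=C(Br)[C@H]2O1
F2 | step 2 | C3,C4-bis(tert-butyldimethylsilyl) ether of F1 | CC1(C)O[C@H]2[C@H](O[Si](C)(C)C(C)(C)C)[C@H](O[Si](C)(C)C(C)(C)C)C=C(Br)[C@H]2O1
F3 | step 2 | C6 ketone with C3,C4-bis(silyloxy) groups and C1,C2-acetonide | CC1(C)O[C@H]2[C@H](O[Si](C)(C)C(C)(C)C)[C@H](O[Si](C)(C)C(C)(C)C)CC(=O)[C@H]2O1
F4 | step 5 | trimethylsilyl dienol ether of 9 (C6–OSiMe3, C1=C6) | CC1(C)O[C@H]2[C@H](O[Si](C)(C)C(C)(C)C)C=CC(O[Si](C)(C)C)=C2O1
F5 | step 6 | O7 benzoate O3 silyl ether acetonide | CC1(C)O[C@H]2[C@H](O[Si](C)(C)C(C)(C)C)C=CC(=O)[C@@]2(COC(=O)c3ccccc3)O1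
F6 | step 6 | O7 benzoate C3 alcohol acetonide | CC1(C)O[C@H]2[C@H](O)C=CC(=O)[C@@]2(COC(=O)c3ccccc3)O1
F0 | step 9 | none | none
A1 | alternative 1 | 2-deoxy-D-glucose (open-chain form) | O=CC[C@@H](O)[C@H](O)[C@H](O)CO
A2 | alternative 1 | methyl 3-O-benzoyl-4-O-(tert-butyldimethylsilyl)-2,6-dideoxy-α-D-threo-hex-5-enopyranoside | CO[C@@H]1C[C@@H](OC(=O)c2ccccc2)[C@H](O[Si](C)(C)C(C)(C)C)C(=C)O1
A3 | alternative 1 | 3-(benzoyloxy)-2-(tert-butyldimethylsilyloxy)-5-hydroxycyclohexanone (Ferrier product) | O=C1C[C@H](O)C[C@@H](OC(=O)c2ccccc2)[C@@H]1O[Si](C)(C)C(C)(C)C
A4 | alternative 2 | diethyl D-tartrate, diethyl (2S,3S)-2,3-dihydroxybutanedioate | CCOC(=O)[C@@H](O)[C@H](O)C(=O)OCC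
A5 | alternative 2 | 1-(tert-butyldimethylsilyloxy)-2-hydroxy-2-(trans-2,2-dimethyl-5-vinyl-1,3-dioxolan-4-yl)pent-4-en-3-one (acyclic dienone) | C=C[C@H]1OC(C)(C)O[C@@H]1[C@@](O)(CO[Si](C)(C)C(C)(C)C)C(=O)C=C
A6 | alternative 2 | cyclohexenone with trans-fused O2/O3 acetonide, free O1 and silylated O7 | CC1(C)O[C@@H]2C=CC(=O)[C@](O)(CO[Si](C)(C)C(C)(C)C)[C@H]2O1
A7 | alternative 3 | (1-hydroxy-4-oxocyclohexa-2,5-dien-1-yl)methyl benzoate (p-quinol) | O=C1C=CC(O)(COC(=O)c2ccccc2)C=C1
A8 | alternative 3 | cis-fused B-phenyl dioxaborolane of the C1,C2-diol enone (C4 ketone, C5=C6) | c1ccccc1B1O[C@H]2CC(=O)C=C[C@@]2(COC(=O)c2ccccc2)O1
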